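## Structural features

The target is an unsymmetrical diaryl ether. Ring A is a phenol (OH at C4) carrying the ether oxygen at C3 and a side chain at C1; ring B is a catechol (OH at C2 and C3) with the ether oxygen at C1 and the same kind of side chain at C5. Each side chain starts at a benzylic all-carbon quaternary stereocentre that bears methyl, vinyl and a (3E)-4,8-dimethylnona-3,7-dienyl chain. The centre on ring A is R and the centre on ring B is S; the priorities are the same at both (aryl > vinyl > chain > methyl), so the two arms have opposite absolute sense, and being eight bonds apart neither can direct the other. Fragile features are the four trisubstituted alkenes (protonation leads to hydration or cation–alkene cyclisation), the two vinyl groups on quaternary carbons, the air-sensitive free catechol, and, in every intermediate with vinyl and allyl on one carbon, a 1,5-diene that can undergo Cope rearrangement on strong heating. The real difficulty is to build two remote quaternary benzylic centres of opposite sense with no neighbouring heteroatom, and to give each an E-configured polyene chain. The key step exploits the CH2–CH= bond two carbons out from each quaternary carbon (Cq–CH2–CH2–CH=C): its alkyl half can be generated as a primary radical from a propanoic acid stub, and its alkenyl half is the same stereodefined nine-carbon iodide for both rings.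

## Logic of the disconnections

29 ⇒ 27. The three O–CH2 bonds of the acetal protecting groups are cut. Free phenols cannot pass through the reductive coupling, and acetals are the only ethers that survive the copper coupling, the ylides, the Grignard reagent and the borane. Nothing is gained in skeleton. The demand is that the forward removal must not use protic acid, because 27 holds four trisubstituted alkenes; it is therefore planned as an aprotic silyl transfer.

27 ⇒ 21 + 26 (twice). In each arm the CH2–CH= bond two carbons from the quaternary carbon is cut. It is an sp3–sp2 bond, so the alkyl side can come from a carboxylic acid and the alkenyl side from an iodide, and both arms need the same 26. Eighteen of the thirty side-chain carbons leave as one achiral fragment, and 21 is a compact core that already holds both stereocentres. The forward step must couple twice, keep the E geometry of 26, and trap each radical before it can attack the vinyl group or the ring.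

21 ⇒ 20 ⇒ 18 ⇒ 16. Only functional groups change: the two ester C–O bonds, then the oxidation level of the terminal carbons, which are traced back to the terminal carbons of two allyl groups. The reason is that catalytic asymmetric α-allylation delivers exactly a three-carbon arm. The demand is that hydroboration of 16 must tell the two allyl alkenes from the two vinyl alkenes; this rests on the vinyl groups sitting directly on quaternary carbons.

16 ⇒ 15 ⇒ 14 + 8. The C=C bond of the ring B vinyl group is cut (carbonyl methylenation), then the bond between the quaternary carbon and its allyl CH2. The quaternary centre is thus made at the α-carbon of an α-branched aldehyde, where a chiral catalyst can choose the face. The forward allylation must be catalyst-controlled and must use the mirror-image catalyst of the ring A arm, which is why the two arms are built in turn.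

14 ⇒ 12 ⇒ 10. The bond between the benzylic carbon and the formyl carbon is cut (one-carbon homologation of a methyl ketone), then the acyl–CH3 bond (ketone from ester). The ester of 10 is the latent acetyl group that keeps ring B silent while ring A is elaborated. The demand is an ester-to-ketone conversion without over-addition and an enol ether hydrolysis that spares the acetals.

10 ⇒ 9 ⇒ 7 + 8 ⇒ 5. The same three bonds are cut on ring A: vinyl C=C, quaternary carbon–allyl, benzylic carbon–formyl. This reduces the ring A arm to an acetyl group. The ylides must react with the ketone or aldehyde and leave the benzoate of ring B alone.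

5 ⇒ 2 + 4. The aryl–O bond on the ring B side of the ether is cut. It is made early, when both rings carry only carbonyl groups and the meta ester helps the bromide to react. The copper coupling must tolerate one ortho alkoxy group on each partner.

2 ⇒ 1 and 4 ⇒ 3. O–CH2 bonds of the acetals are cut. In 1 only the hydroxyl para to the acetyl group may be protected, which relies on its higher acidity.

26 ⇒ 24 ⇒ 22. The C–I bond and the C–CH3 bond across the alkene are cut (syn carbometalation of an alkyne fixes E), and the alkyne comes from the methyl ketone by formal dehydration.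

## Other disconnections considered

Alternative 1: Both bonds between a quaternary carbon and the first CH2 of its chain are cut.
- Forward step: biscarbamate A1 (R at the ring A carbinol carbon, S at the ring B one) would be deprotonated at both benzylic positions with sec-butyllithium and borylated with homogeranyl boronate A2. Twofold 1,2-shift with loss of carbamate would give bis(tertiary boronate) A3. Stereoretentive vinylation at boron (Zweifel olefination) and desilylation would then lead to 29.
- In its favour: the whole eleven-carbon chain arrives with its E alkene in one bond. The configuration is copied stereospecifically from secondary carbinols that are easy to set by ketone reduction, and no alkene has to be told from another. In convergence and in step count after the diaryl ether it is the better plan.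
- Against it: the two carbinols need opposite sense, so the two ketones must still be reduced one after the other with mirror reagents; here it is only the equal of the chosen plan. Para-oxygenated benzylic ate complexes are the class most prone to dissociate before the shift, which would let the carbanion racemise. The ether oxygen can direct ring lithiation, and the vinylation uses iodine beside four trisubstituted alkenes.
- Comparison: this plan asks a twofold cryogenic carbanion step to carry the stereochemistry. The chosen plan sets the centres by catalysis on small intermediates and gives the twofold step no stereochemical duty.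

Alternative 2: The C1–C6 and C2–C3 bonds of ring A are cut.
- Forward step: an enamine of aldehyde A4 would add to vinyl ketone A5 and the adduct would condense in the same operation to cyclohexenone A6. Dehydrogenation of that ring and acetal removal would lead to 29.
- In its favour: the ether oxygen is attached by a plain phenol alkylation, so no hindered metal-catalysed C–O coupling is needed; on this bond it is better than the chosen plan. The ring-forming step is classical polar chemistry with unambiguous regiochemistry, at least its equal in predictability.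
- Against it: A4 and A5 each already contain a complete side chain with its quaternary centre, so the real difficulty is only moved and must be solved twice on unrelated scaffolds. The enamine must react at a carbon next to a quaternary centre. The ring must then be aromatised by an oxidant in the presence of six alkenes with allylic hydrogens.
- Comparison: in step economy it is clearly worse.

Alternative 3: Four C–C bonds of ring B are cut.
- Forward step: irradiation of diazoketone A7 with ethynyl ether A8, then heating, would give phenol A9 through a Wolff shift, a ketene–alkyne [2+2] addition, a four-electron ring opening and a six-electron ring closure.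
- In its favour: two chiral halves are united late, the substitution pattern of ring B is fixed by the mechanism, and the ether oxygen is in place without a coupling. In convergence it is better than the chosen plan.
- Against it: A9 lacks the hydroxyl between the ether oxygen and the phenol, so a regioselective ortho-oxidation on a polyene-bearing ring would still be needed. Ultraviolet light meets aryl–C–vinyl and vinyl–C–vinyl units that can rearrange, and the ketene stage has alkenes within reach for intramolecular [2+2] addition. Aryl ethynyl ethers are sensitive, and both halves again need complete arms.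
- Comparison: the chosen plan keeps the polyene out of the molecule until the step before last and uses only ground-state chemistry, at the price of a longer linear sequence.

Key step: step 16

Remark on the chemistry: the enantiomer of TRIP (3,3'-bis(2,4,6-triisopropylphenyl)-1,1'-binaphthyl-2,2'-diyl hydrogen phosphate) that gives the (S)-2-aryl-2-methylpent-4-enal in step 5 is chosen by trial, and its mirror image is used in step 9.

## Route

Step 1
Reactants: 1 3',4'-dihydroxyacetophenone
Product: 2 1-[3-hydroxy-4-(methoxymethoxy)phenyl]ethan-1-one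
Conditions: MOMCl (1.05 equiv), K2CO3 (1.0 equiv), acetone, 0 °C to rt
Reagents that add atoms: chloromethyl methyl ether, COCCl
Why: Williamson-type O-alkylation; the hydroxyl para to the acetyl group is the more acidic, so one equivalent of weak base should ionise and alkylate it alone and leave the meta hydroxyl free for the ether coupling.

Step 2
Reactants: 3 methyl 3-bromo-4,5-dihydroxybenzoate
Product: 4 methyl 3-bromo-4,5-bis(methoxymethoxy)benzoate
Conditions: MOMCl (3 equiv), i-Pr2NEt (4 equiv), CH2Cl2, 0 °C to rt
Reagents that add atoms: chloromethyl methyl ether, COCCl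
Why: Exhaustive O-alkylation (acetal protection) of both phenols; ester and aryl bromide are inert to the amine base and the chloromethyl ether.

Step 3
Reactants: 2 ring A phenol; 4 ring B aryl bromide
Product: 5 methyl 3-[5-acetyl-2-(methoxymethoxy)phenoxy]-4,5-bis(methoxymethoxy)benzoate
Conditions: CuI (10 mol%), picolinic acid (20 mol%), K3PO4 (2 equiv), DMSO, 90 °C
Reagents that add atoms: none
Why: Ullmann-type diaryl ether synthesis: the picolinate complex of monovalent copper takes up the phenoxide of 2, inserts into the C–Br bond of 4 (helped by the meta ester) and eliminates the ether; this ligand tolerates one ortho alkoxy group on each partner, and the acetals, ketone and ester should survive K3PO4 at this temperature.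

Step 4
Reactants: 5 keto ester diaryl ether
Product: 7 methyl 3-[2-(methoxymethoxy)-5-(1-oxopropan-2-yl)phenoxy]-4,5-bis(methoxymethoxy)benzoate (racemic at the aldehyde α-carbon), via ring A methyl enol ether 6 (not isolated)
Conditions: Ph3P(CH2OMe)Cl, KN(SiMe3)2, THF, 0 °C to rt; then 1 M HCl (aq), rt
Reagents that add atoms: (methoxymethyl)triphenylphosphonium chloride, COC[P+](c1ccccc1)(c1ccccc1)c1ccccc1.[Cl-]; water, O
Why: Wittig reaction of the aryl methyl ketone with the methoxymethylene ylide (the benzoate is far less electrophilic), then hydrolysis of the enol ether, which is protonated on carbon much faster than formaldehyde acetals ionise in dilute acid at room temperature; the α-centre is left racemic because step 5 erases and resets it.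

Step 5
Reactants: 7 ring A 2-arylpropanal; 8 allyl alcohol
Product: 9 methyl 3-{2-(methoxymethoxy)-5-[(2S)-2-methyl-1-oxopent-4-en-2-yl]phenoxy}-4,5-bis(methoxymethoxy)benzoate
Conditions: Pd(PPh3)4 (3 mol%), TRIP (3 mol%, its enantiomer chosen for the S aldehyde), Ph2CHNH2 (40 mol%), 5 Å MS, toluene, 40 °C; then 1 M HCl/Et2O, rt
Reagents that add atoms: none
Why: Catalytic asymmetric α-allylation of an α-branched aldehyde (enamine catalysis combined with Tsuji–Trost allylation): the amine turns 7 into an enamine, zerovalent palladium and the acid ionise 8 to a π-allyl cation paired with the chiral phosphate, and the hydrogen-bonded phosphate selects the enamine face, planned to give the S aldehyde; the aryl group has no ortho substituent, the case for which this catalysis is established.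

Step 6
Reactants: 9 ring A quaternary aldehyde
Product: 10 methyl 3-{2-(methoxymethoxy)-5-[(3R)-3-methylhexa-1,5-dien-3-yl]phenoxy}-4,5-bis(methoxymethoxy)benzoate
Conditions: Ph3PCH3Br, KN(SiMe3)2, THF, 0 °C to rt
Reagents that add atoms: methyltriphenylphosphonium bromide, C[P+](c1ccccc1)(c1ccccc1)c1ccccc1.[Br-]
Why: Wittig methylenation of a non-enolisable aldehyde, so the centre cannot epimerise (the descriptor changes from S to R only because vinyl ranks below aryl); a small excess of ylide at 0 °C should leave the benzoate alone, and the 1,5-diene is kept well below Cope temperatures from here on.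

Step 7
Reactants: 10 ring A diene ester
Product: 12 1-[3-{2-(methoxymethoxy)-5-[(3R)-3-methylhexa-1,5-dien-3-yl]phenoxy}-4,5-bis(methoxymethoxy)phenyl]ethan-1-one, via Weinreb amide 11 (not isolated)
Conditions: MeNH(OMe)·HCl, i-PrMgCl, THF, −20 °C; then MeMgBr, 0 °C
Reagents that add atoms: methylmagnesium bromide, C[Mg]Br
Why: One-pot ester-to-ketone conversion through a Weinreb amide: the magnesium amide displaces methoxide, and the chelated adduct of 11 with MeMgBr releases the ketone only on work-up, which prevents over-addition; diene and acetals are inert to Grignard reagents.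

Step 8
Reactants: 12 ring B methyl ketone
Product: 14 2-[3-{2-(methoxymethoxy)-5-[(3R)-3-methylhexa-1,5-dien-3-yl]phenoxy}-4,5-bis(methoxymethoxy)phenyl]propanal (both epimers at C2), via ring B methyl enol ether 13 (not isolated)
Conditions: Ph3P(CH2OMe)Cl, KN(SiMe3)2, THF, 0 °C to rt; then 1 M HCl (aq), rt
Reagents that add atoms: (methoxymethyl)triphenylphosphonium chloride, COC[P+](c1ccccc1)(c1ccccc1)c1ccccc1.[Cl-]; water, O
Why: Same Wittig homologation and enol ether hydrolysis as step 4; the monosubstituted alkenes of the ring A arm are not protonated by dilute acid, and the new α-centre is again left unassigned.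

Step 9
Reactants: 14 ring B 2-arylpropanal; 8 allyl alcohol
Product: 15 (2R)-2-[3-{2-(methoxymethoxy)-5-[(3R)-3-methylhexa-1,5-dien-3-yl]phenoxy}-4,5-bis(methoxymethoxy)phenyl]-2-methylpent-4-enal
Conditions: Pd(PPh3)4 (3 mol%), TRIP (3 mol%, its enantiomer chosen for the 2R aldehyde), Ph2CHNH2 (40 mol%), 5 Å MS, toluene, 40 °C; then 1 M HCl/Et2O, rt
Reagents that add atoms: none
Why: Same enamine and Tsuji–Trost α-allylation as step 5 with the mirror-image phosphoric acid, so that the opposite enamine face is allylated and the R aldehyde should result; the ring A centre is eight bonds away, so catalyst control should decide.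

Step 10
Reactants: 15 ring B quaternary aldehyde
Product: 16 1,2-bis(methoxymethoxy)-3-{2-(methoxymethoxy)-5-[(3R)-3-methylhexa-1,5-dien-3-yl]phenoxy}-5-[(3S)-3-methylhexa-1,5-dien-3-yl]benzene
Conditions: Ph3PCH3Br, KN(SiMe3)2, THF, 0 °C to rt
Reagents that add atoms: methyltriphenylphosphonium bromide, C[P+](c1ccccc1)(c1ccccc1)c1ccccc1.[Br-]
Why: Wittig methylenation as in step 6; gives the second vinyl group on a centre that cannot epimerise (descriptor S after the change of priorities).

Step 11
Reactants: 16 tetraene
Product: 18 (4R)-4-[3-{5-[(3S)-6-hydroxy-3-methylhex-1-en-3-yl]-2,3-bis(methoxymethoxy)phenoxy}-4-(methoxymethoxy)phenyl]-4-methylhex-5-en-1-ol, via twofold alkylborane 17 (not isolated)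
Conditions: 9-BBN (2.3 equiv), THF, 0 °C to rt; then NaOH, H2O2, 0 °C to rt
Reagents that add atoms: hydrogen peroxide, OO
Why: Anti-Markovnikov hydroboration–oxidation: the bulky dialkylborane should add to the terminal carbon of each allyl group, whose alkene is one CH2 away from the quaternary carbon, much faster than to the vinyl groups that sit directly on the quaternary carbons; alkaline peroxide replaces boron by hydroxyl and no stereocentre is touched.

Step 12
Reactants: 18 diol
Product: 20 (4R)-4-[3-{5-[(3S)-5-carboxy-3-methylpent-1-en-3-yl]-2,3-bis(methoxymethoxy)phenoxy}-4-(methoxymethoxy)phenyl]-4-methylhex-5-enoic acid, via dialdehyde 19 (not isolated)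
Conditions: TEMPO (20 mol%), PhI(OAc)2 (4.5 equiv), MeCN/H2O (1:1), rt
Reagents that add atoms: water, O
Why: Nitroxyl-catalysed oxidation (oxoammonium salt regenerated by the iodine reagent) of both primary alcohols through the aldehyde hydrates to the acids; alkenes, acetals and aryl ethers should not be oxidised under these near-neutral conditions.

Step 13
Reactants: 20 diacid
Product: 21 bis(1,3-dioxoisoindolin-2-yl) diester of 20 (bis(N-hydroxyphthalimide ester); R at the ring A arm, S at the ring B arm)
Conditions: N-hydroxyphthalimide (2.4 equiv), DIC (2.4 equiv), DMAP (10 mol%), CH2Cl2, rt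
Reagents that add atoms: N-hydroxyphthalimide, ON1C(=O)c2ccccc2C1=O
Why: Carbodiimide (Steglich-type) esterification of both acids; gives the two redox-active esters needed for the coupling.

Step 14
Reactants: 22 6-methylhept-5-en-2-one
Product: 24 6-methylhept-5-en-1-yne, via enol phosphate 23 (not isolated)
Conditions: LiN(i-Pr)2, THF, −78 °C; ClP(O)(OEt)2; then LiN(i-Pr)2 (2.3 equiv), −78 °C to rt
Reagents that add atoms: none
Why: Kinetic deprotonation at the methyl group, O-phosphorylation and base-induced elimination of diethyl phosphate (methyl ketone to terminal alkyne); the trisubstituted alkene is a spectator.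

Step 15
Reactants: 24 6-methylhept-5-en-1-yne
Product: 26 (1E)-1-iodo-2,6-dimethylhepta-1,5-diene, via alkenylalane 25 (not isolated)
Conditions: Me3Al (2 equiv), Cp2ZrCl2 (25 mol%), CH2Cl2, 0 °C to rt; then I2, THF, −30 to 0 °C
Reagents that add atoms: trimethylaluminium, C[Al](C)C; iodine, II
Why: Zirconium-catalysed syn carboalumination places methyl on the inner and aluminium on the terminal alkyne carbon, and iodinolysis replaces aluminium with retention, which fixes the E geometry.

Step 16
Reactants: 21 bis(N-hydroxyphthalimide ester); 26 (1E)-1-iodo-2,6-dimethylhepta-1,5-diene (two equivalents react)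
Product: 27 1,2-bis(methoxymethoxy)-3-{2-(methoxymethoxy)-5-[(3R,6E)-3,7,11-trimethyldodeca-1,6,10-trien-3-yl]phenoxy}-5-[(3S,6E)-3,7,11-trimethyldodeca-1,6,10-trien-3-yl]benzene
Conditions: 26 (5 equiv), NiCl2·6H2O (40 mol%), 2,2'-bipyridine (40 mol%), AgNO3 (0.6 equiv), DMF, Mg anode, RVC cathode, constant current, rt
Reagents that add atoms: none
Why: This is a nickel-electrocatalytic decarboxylative alkenylation, a reductive cross-coupling of a redox-active ester with an alkenyl halide of the known kind used to assemble polyene terpenoids, run here on two esters in one operation. Bipyridine-ligated nickel is reduced at the silver-coated cathode to a low-valent state that inserts into the C–I bond of 26; each ester of 21 accepts one electron and fragments to phthalimide anion, CO2 and a primary alkyl radical; the radical is captured by the divalent alkenylnickel species and the resulting trivalent nickel eliminates the C(sp3)–C(sp2) bond, while the magnesium anode supplies the electrons. No ring is closed and no stereocentre is formed; both quaternary centres lie two carbons from the reacting carbon and are not touched. The E geometry is that of 26, because insertion into and elimination from an alkenyl carbon go with retention. The step needs radical capture by nickel to outrun the radical's own reactions, and the substrate secures this: toward the vinyl group it is a pent-4-enyl radical with only 4-exo or 5-endo closure open to it, and toward the ring it is a 3-arylpropyl radical for which aryl transfer would be a 1,3-shift through a four-membered spiro transition state. Cross-coupling must also beat reduction and homocoupling, which an excess of 26 and two identical, mutually remote esters should favour. The neutral, base-free medium should leave vinyl groups, acetals and the diaryl ether unchanged.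

Step 17
Reactants: 27 tris(methoxymethyl) ether
Product: 29 3-{2-hydroxy-5-[(3R,6E)-3,7,11-trimethyldodeca-1,6,10-trien-3-yl]phenoxy}-5-[(3S,6E)-3,7,11-trimethyldodeca-1,6,10-trien-3-yl]benzene-1,2-diol, via tris(trimethylsilyl) ether 28 (not isolated)
Conditions: Me3SiOTf (9 equiv), 2,2'-bipyridyl (12 equiv), MeCN, 0 °C to rt; then H2O, rt, under argon
Reagents that add atoms: none
Why: Aprotic acetal cleavage by silyl transfer: the N-silylpyridinium salt converts each aryl methoxymethyl ether into the aryl silyl ether and an N-(methoxymethyl)pyridinium salt, and water then hydrolyses the three silyl ethers; no free strong Brønsted acid is present, so the four trisubstituted alkenes should not be protonated, and exclusion of air protects the catechol.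

## Compound list

1 | 3',4'-dihydroxyacetophenone | CC(=O)c1ccc(O)c(O)c1 | starting material
2 | 1-[3-hydroxy-4-(methoxymethoxy)phenyl]ethan-1-one | CC(=O)c1ccc(OCOC)c(O)c1 | intermediate
3 | methyl 3-bromo-4,5-dihydroxybenzoate | COC(=O)c1cc(O)c(O)c(Br)c1 | starting material
4 | methyl 3-bromo-4,5-bis(methoxymethoxy)benzoate | COC(=O)c1cc(OCOC)c(OCOC)c(Br)c1 | intermediate
5 | methyl 3-[5-acetyl-2-(methoxymethoxy)phenoxy]-4,5-bis(methoxymethoxy)benzoate | CC(=O)c1ccc(OCOC)c(Oc2cc(C(=O)OC)cc(OCOC)c2OCOC)c1 | intermediate
6 | methyl 3-[5-(1-methoxyprop-1-en-2-yl)-2-(methoxymethoxy)phenoxy]-4,5-bis(methoxymethoxy)benzoate (E/Z mixture, formed in situ) | COC=C(C)c1ccc(OCOC)c(Oc2cc(C(=O)OC)cc(OCOC)c2OCOC)c1 | intermediate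
7 | methyl 3-[2-(methoxymethoxy)-5-(1-oxopropan-2-yl)phenoxy]-4,5-bis(methoxymethoxy)benzoate (racemic) | CC(C=O)c1ccc(OCOC)c(Oc2cc(C(=O)OC)cc(OCOC)c2OCOC)c1 | intermediate
8 | allyl alcohol (prop-2-en-1-ol) | C=CCO | starting material
9 | methyl 3-{2-(methoxymethoxy)-5-[(2S)-2-methyl-1-oxopent-4-en-2-yl]phenoxy}-4,5-bis(methoxymethoxy)benzoate | O=C[C@@](C)(CC=C)c1ccc(OCOC)c(Oc2cc(C(=O)OC)cc(OCOC)c2OCOC)c1 | intermediate
10 | methyl 3-{2-(methoxymethoxy)-5-[(3R)-3-methylhexa-1,5-dien-3-yl]phenoxy}-4,5-bis(methoxymethoxy)benzoate | C=C[C@@](C)(CC=C)c1ccc(OCOC)c(Oc2cc(C(=O)OC)cc(OCOC)c2OCOC)c1 | intermediate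
11 | N-methoxy-N-methyl-3-{2-(methoxymethoxy)-5-[(3R)-3-methylhexa-1,5-dien-3-yl]phenoxy}-4,5-bis(methoxymethoxy)benzamide (formed in situ) | C=C[C@@](C)(CC=C)c1ccc(OCOC)c(Oc2cc(C(=O)N(C)OC)cc(OCOC)c2OCOC)c1 | intermediate
12 | 1-[3-{2-(methoxymethoxy)-5-[(3R)-3-methylhexa-1,5-dien-3-yl]phenoxy}-4,5-bis(methoxymethoxy)phenyl]ethan-1-one | C=C[C@@](C)(CC=C)c1ccc(OCOC)c(Oc2cc(C(C)=O)cc(OCOC)c2OCOC)c1 | intermediate
13 | 1-(1-methoxyprop-1-en-2-yl)-3,4-bis(methoxymethoxy)-5-{2-(methoxymethoxy)-5-[(3R)-3-methylhexa-1,5-dien-3-yl]phenoxy}benzene (E/Z mixture, formed in situ) | C=C[C@@](C)(CC=C)c1ccc(OCOC)c(Oc2cc(C(C)=COC)cc(OCOC)c2OCOC)c1 | intermediate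
14 | 2-[3-{2-(methoxymethoxy)-5-[(3R)-3-methylhexa-1,5-dien-3-yl]phenoxy}-4,5-bis(methoxymethoxy)phenyl]propanal (both epimers at C2) | C=C[C@@](C)(CC=C)c1ccc(OCOC)c(Oc2cc(C(C)C=O)cc(OCOC)c2OCOC)c1 | intermediate
15 | (2R)-2-[3-{2-(methoxymethoxy)-5-[(3R)-3-methylhexa-1,5-dien-3-yl]phenoxy}-4,5-bis(methoxymethoxy)phenyl]-2-methylpent-4-enal | C=C[C@@](C)(CC=C)c1ccc(OCOC)c(Oc2cc([C@](C)(C=O)CC=C)cc(OCOC)c2OCOC)c1 | intermediate
16 | 1,2-bis(methoxymethoxy)-3-{2-(methoxymethoxy)-5-[(3R)-3-methylhexa-1,5-dien-3-yl]phenoxy}-5-[(3S)-3-methylhexa-1,5-dien-3-yl]benzene | C=C[C@@](C)(CC=C)c1ccc(OCOC)c(Oc2cc([C@](C)(C=C)CC=C)cc(OCOC)c2OCOC)c1 | intermediate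
17 | twofold B-alkyl-9-borabicyclo[3.3.1]nonane adduct of 16 (boron on the terminal carbon of each former allyl group, both vinyl groups intact; formed in situ) | C=C[C@@](C)(CCCB1C2CCCC1CCC2)c1ccc(OCOC)c(Oc2cc([C@](C)(C=C)CCCB3C4CCCC3CCC4)cc(OCOC)c2OCOC)c1 | intermediate
18 | (4R)-4-[3-{5-[(3S)-6-hydroxy-3-methylhex-1-en-3-yl]-2,3-bis(methoxymethoxy)phenoxy}-4-(methoxymethoxy)phenyl]-4-methylhex-5-en-1-ol | C=C[C@@](C)(CCCO)c1ccc(OCOC)c(Oc2cc([C@](C)(C=C)CCCO)cc(OCOC)c2OCOC)c1 | intermediate
19 | (4R)-4-[3-{2,3-bis(methoxymethoxy)-5-[(3S)-3-methyl-6-oxohex-1-en-3-yl]phenoxy}-4-(methoxymethoxy)phenyl]-4-methylhex-5-enal (formed in situ) | C=C[C@@](C)(CCC=O)c1ccc(OCOC)c(Oc2cc([C@](C)(C=C)CCC=O)cc(OCOC)c2OCOC)c1 | intermediate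
20 | (4R)-4-[3-{5-[(3S)-5-carboxy-3-methylpent-1-en-3-yl]-2,3-bis(methoxymethoxy)phenoxy}-4-(methoxymethoxy)phenyl]-4-methylhex-5-enoic acid | C=C[C@@](C)(CCC(=O)O)c1ccc(OCOC)c(Oc2cc([C@](C)(C=C)CCC(=O)O)cc(OCOC)c2OCOC)c1 | intermediate
21 | bis(1,3-dioxoisoindolin-2-yl) diester of 20 (R at the ring A arm, S at the ring B arm) | C=C[C@@](C)(CCC(=O)ON1C(=O)c2ccccc2C1=O)c1ccc(OCOC)c(Oc2cc([C@](C)(C=C)CCC(=O)ON3C(=O)c4ccccc4C3=O)cc(OCOC)c2OCOC)c1 | intermediate
22 | 6-methylhept-5-en-2-one | CC(=O)CCC=C(C)C | starting material
23 | diethyl 6-methylhepta-1,5-dien-2-yl phosphate (formed in situ) | C=C(CCC=C(C)C)OP(=O)(OCC)OCC | intermediate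
24 | 6-methylhept-5-en-1-yne | C#CCCC=C(C)C | intermediate
25 | [(1E)-2,6-dimethylhepta-1,5-dien-1-yl]dimethylaluminium (formed in situ) | C[Al](C)/C=C(\C)CCC=C(C)C | intermediate
26 | (1E)-1-iodo-2,6-dimethylhepta-1,5-diene | I/C=C(\C)CCC=C(C)C | intermediate
27 | 1,2-bis(methoxymethoxy)-3-{2-(methoxymethoxy)-5-[(3R,6E)-3,7,11-trimethyldodeca-1,6,10-trien-3-yl]phenoxy}-5-[(3S,6E)-3,7,11-trimethyldodeca-1,6,10-trien-3-yl]benzene | C=C[C@@](C)(CC/C=C(\C)CCC=C(C)C)c1ccc(OCOC)c(Oc2cc([C@](C)(C=C)CC/C=C(\C)CCC=C(C)C)cc(OCOC)c2OCOC)c1 | intermediate
28 | tris(trimethylsilyl) ether of 29 (formed in situ) | C=C[C@@](C)(CC/C=C(\C)CCC=C(C)C)c1ccc(O[Si](C)(C)C)c(Oc2cc([C@](C)(C=C)CC/C=C(\C)CCC=C(C)C)cc(O[Si](C)(C)C)c2O[Si](C)(C)C)c1 | intermediate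
29 | 3-{2-hydroxy-5-[(3R,6E)-3,7,11-trimethyldodeca-1,6,10-trien-3-yl]phenoxy}-5-[(3S,6E)-3,7,11-trimethyldodeca-1,6,10-trien-3-yl]benzene-1,2-diol | C=C[C@@](C)(CC/C=C(\C)CCC=C(C)C)c1ccc(O)c(Oc2cc([C@](C)(C=C)CC/C=C(\C)CCC=C(C)C)cc(O)c2O)c1 | target

## Step count and risks

Total step count: 17 (steps 1–13, 16 and 17 for the core and the end game, steps 14 and 15 for 26). Longest linear sequence: 14 steps (1, 3–13, 16, 17).

Least certain steps:

Step 16 (key step). The most likely failure is incomplete twofold coupling: one radical is reduced by hydrogen abstraction, or the alkenylnickel species is lost to homocoupling before the second ester has reacted, so that only one arm is extended. Fallback: the same two bonds are made by a thermal nickel-catalysed decarboxylative alkenylation with a preformed organozinc reagent. 26 is treated with t-BuLi at −78 °C and then ZnCl2 to give [(1E)-2,6-dimethylhepta-1,5-dien-1-yl]zinc chloride F1, which is coupled with 21 under Ni(acac)2 and 2,2'-bipyridine in THF/DMF at rt. The fallback sets out from 21 and 26 and returns at 27.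

Step 11. The most likely failure is insufficient discrimination between the allyl and the vinyl alkenes, so that boron also adds to one or both vinyl groups, or one allyl group is left unreacted. Fallback: the alkenes are told apart by metathesis instead, where an alkene on a fully substituted carbon is practically inert. 16 undergoes twofold cross-metathesis with vinylboronic acid pinacol ester (second-generation Hoveyda–Grubbs catalyst, CH2Cl2, 40 °C) to give the twofold (E)-alkenyl pinacol boronate F2. NaBO3·4H2O in THF/H2O converts it into dialdehyde 19, here isolated, and NaClO2/NaH2PO4 with 2-methylbut-2-ene gives 20. The fallback sets out from 16 and returns at 20.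

Step 9 (step 5 shares the risk on a simpler substrate). The most likely failure is poor enantiofacial control or slow enamine formation with the larger aryl group, which would give the wrong diastereomer of 15 that the remote ring A centre makes hard to separate. Fallback: the centre is set by a palladium-catalysed, branch-selective enantioselective allyl–allyl cross-coupling.
- 12 is converted with triethyl phosphonoacetate and NaH (Horner–Wadsworth–Emmons) into the (2E)-3-arylbut-2-enoate F3.
- i-Bu2AlH reduces it to the (2E)-3-arylbut-2-en-1-ol F4.
- N-chlorosuccinimide and dimethyl sulfide give the (2E)-allylic chloride F5.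
- Allylboronic acid pinacol ester, Pd2(dba)3, the appropriate enantiomer of 2,2'-bis(di-2-furylphosphino)-6,6'-dimethoxy-1,1'-biphenyl and CsF in THF then join the two allyl units at the substituted terminus.

The fallback sets out from 12 and returns at 16, bypassing steps 8 to 10.

Step 17. The most likely failure is incomplete cleavage of the flanked central acetal on ring B, or alkylation of the electron-rich rings by the methoxymethyl fragment, together with oxidation of the catechol during hydrolysis. Fallback: the protecting groups are exchanged before the acid-sensitive alkenes exist.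
- 21 is treated with CF3CO2H in wet CH2Cl2 at 0 °C to give the triphenol bis(N-hydroxyphthalimide ester) F6.
- i-Pr3SiOTf and 2,6-lutidine give the tris(triisopropylsilyl) ether bis(N-hydroxyphthalimide ester) F7.
- Coupling with 26 under the conditions of step 16 gives the tris(triisopropylsilyl) ether F8 of the target.
- Bu4NF buffered with acetic acid in THF at 0 °C releases 29.

The fallback sets out from 21 and returns at 29.

Step 3. The most likely failure is slow C–O bond formation with an ortho alkoxy group on each partner, with reduction of the C–Br bond or aldol condensation of the ketone taking over at the temperature needed. Fallback: the ether is made by oxidative copper coupling at room temperature. 4 is borylated (B2pin2, Pd(dppf)Cl2, KOAc, dioxane, 80 °C) to methyl 3,4-bis(methoxymethoxy)-5-(4,4,5,5-tetramethyl-1,3,2-dioxaborolan-2-yl)benzoate F9, which is coupled with 2 under Cu(OAc)2, pyridine and molecular sieves in air (Chan–Lam coupling). The fallback sets out from 4 and returns at 5.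

## Further compounds

F1 | step 16 | [(1E)-2,6-dimethylhepta-1,5-dien-1-yl]zinc chloride | Cl[Zn]/C=C(\C)CCC=C(C)C
F2 | step 11 | twofold (E)-alkenyl pinacol boronate from 16 (each former allyl group now CH2–CH=CH–B(pin)) | C=C[C@@](C)(C/C=C/B1OC(C)(C)C(C)(C)O1)c1ccc(OCOC)c(Oc2cc([C@](C)(C=C)C/C=C/B3OC(C)(C)C(C)(C)O3)cc(OCOC)c2OCOC)c1
F3 | step 9 | ethyl (2E)-3-[3-{2-(methoxymethoxy)-5-[(3R)-3-methylhexa-1,5-dien-3-yl]phenoxy}-4,5-bis(methoxymethoxy)phenyl]but-2-enoate | C=C[C@@](C)(CC=C)c1ccc(OCOC)c(Oc2cc(/C(C)=C/C(=O)OCC)cc(OCOC)c2OCOC)c1
F4 | step 9 | (2E)-3-[3-{2-(methoxymethoxy)-5-[(3R)-3-methylhexa-1,5-dien-3-yl]phenoxy}-4,5-bis(methoxymethoxy)phenyl]but-2-en-1-ol | C=C[C@@](C)(CC=C)c1ccc(OCOC)c(Oc2cc(/C(C)=C/CO)cc(OCOC)c2OCOC)c1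
F5 | step 9 | 5-[(2E)-4-chlorobut-2-en-2-yl]-1,2-bis(methoxymethoxy)-3-{2-(methoxymethoxy)-5-[(3R)-3-methylhexa-1,5-dien-3-yl]phenoxy}benzene | C=C[C@@](C)(CC=C)c1ccc(OCOC)c(Oc2cc(/C(C)=C/CCl)cc(OCOC)c2OCOC)c1
F6 | step 17 | triphenol bis(N-hydroxyphthalimide ester) (21 without its three methoxymethyl groups) | C=C[C@@](C)(CCC(=O)ON1C(=O)c2ccccc2C1=O)c1ccc(O)c(Oc2cc([C@](C)(C=C)CCC(=O)ON3C(=O)c4ccccc4C3=O)cc(O)c2O)c1
F7 | step 17 | tris(triisopropylsilyl) ether bis(N-hydroxyphthalimide ester) | C=C[C@@](C)(CCC(=O)ON1C(=O)c2ccccc2C1=O)c1ccc(O[Si](C(C)C)(C(C)C)C(C)C)c(Oc2cc([C@](C)(C=C)CCC(=O)ON3C(=O)c4ccccc4C3=O)cc(O[Si](C(C)C)(C(C)C)C(C)C)c2O[Si](C(C)C)(C(C)C)C(C)C)c1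
F8 | step 17 | tris(triisopropylsilyl) ether of 29 | C=C[C@@](C)(CC/C=C(\C)CCC=C(C)C)c1ccc(O[Si](C(C)C)(C(C)C)C(C)C)c(Oc2cc([C@](C)(C=C)CC/C=C(\C)CCC=C(C)C)cc(O[Si](C(C)C)(C(C)C)C(C)C)c2O[Si](C(C)C)(C(C)C)C(C)C)c1
F9 | step 3 | methyl 3,4-bis(methoxymethoxy)-5-(4,4,5,5-tetramethyl-1,3,2-dioxaborolan-2-yl)benzoate | COC(=O)c1cc(OCOC)c(OCOC)c(B2OC(C)(C)C(C)(C)O2)c1
A1 | alternative 1 | diaryl ether bis(N,N-diisopropylcarbamate) of the two 1-arylethanols, R at the ring A carbinol carbon and S at the ring B one, phenols as triisopropylsilyl ethers | C[C@@H](OC(=O)N(C(C)C)C(C)C)c1ccc(O[Si](C(C)C)(C(C)C)C(C)C)c(Oc2cc([C@H](C)OC(=O)N(C(C)C)C(C)C)cc(O[Si](C(C)C)(C(C)C)C(C)C)c2O[Si](C(C)C)(C(C)C)C(C)C)c1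
A2 | alternative 1 | 2-[(3E)-4,8-dimethylnona-3,7-dien-1-yl]-4,4,5,5-tetramethyl-1,3,2-dioxaborolane (homogeranyl pinacol boronate) | CC(C)=CCC/C(C)=C/CCB1OC(C)(C)C(C)(C)O1
A3 | alternative 1 | diaryl ether bis(tertiary pinacol boronate) with both quaternary centres set, phenols as triisopropylsilyl ethers | CC1(C)OB(OC1(C)C)[C@@](C)(CC/C=C(\C)CCC=C(C)C)c1ccc(O[Si](C(C)C)(C(C)C)C(C)C)c(Oc2cc([C@](C)(B3OC(C)(C)C(C)(C)O3)CC/C=C(\C)CCC=C(C)C)cc(O[Si](C(C)C)(C(C)C)C(C)C)c2O[Si](C(C)C)(C(C)C)C(C)C)c1
A4 | alternative 2 | (3S,6E)-3-ethenyl-3,7,11-trimethyldodeca-6,10-dienal | O=CC[C@@](C)(C=C)CC/C=C(\C)CCC=C(C)C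
A5 | alternative 2 | 1-{2,3-bis(methoxymethoxy)-5-[(3S,6E)-3,7,11-trimethyldodeca-1,6,10-trien-3-yl]phenoxy}but-3-en-2-one | C=CC(=O)COc1cc([C@](C)(C=C)CC/C=C(\C)CCC=C(C)C)cc(OCOC)c1OCOC
A6 | alternative 2 | 2-aryloxy-4-alkylcyclohex-2-en-1-one (ring CH centre unassigned) | O=C1CCC([C@@](C)(C=C)CC/C=C(\C)CCC=C(C)C)C=C1Oc1cc([C@](C)(C=C)CC/C=C(\C)CCC=C(C)C)cc(OCOC)c1OCOC
A7 | alternative 3 | (4S,7E)-1-diazo-4-ethenyl-4,8,12-trimethyl-3-methylidenetrideca-7,11-dien-2-one | [N-]=[N+]=CC(=O)C(=C)[C@](C)(C=C)CC/C=C(\C)CCC=C(C)C
A8 | alternative 3 | 2-(ethynyloxy)-1-(methoxymethoxy)-4-[(3R,6E)-3,7,11-trimethyldodeca-1,6,10-trien-3-yl]benzene | C#COc1cc([C@@](C)(C=C)CC/C=C(\C)CCC=C(C)C)ccc1OCOC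
A9 | alternative 3 | 3-aryloxy-5-alkylphenol with ring B formed and both arms in place (ring A phenol as methoxymethyl ether) | C=C[C@@](C)(CC/C=C(\C)CCC=C(C)C)c1ccc(OCOC)c(Oc2cc([C@](C)(C=C)CC/C=C(\C)CCC=C(C)C)cc(O)c2)c1
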